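Retrosynthesis: the first cuts are the two CH2–C bonds that tie the arms on C3 and C5 of ring A (the central benzene) to the free ring carbon of ring B (acetylfilicinic acid) and ring C (propionylfilicinic acid). C1–C2 and C5–C6 of ring A are cut next.
Feature used: in ring A (C1 butyryl; C2, C4, C6 oxygen; C3, C5 CH2 arms) the run C2–C3–C4–C5 is a 2,4-disubstituted acetoacetate (C2 = ester carbon, C4 = ketone carbon). C1–C6 is a butyryl alkyne oxygenated at its far carbon, so an electron-rich diene and a push–pull ynone give the hexasubstituted ring at its final oxidation level.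
Forward: a crossed Claisen acylation sets two unlike arms (CH2OMe for C3, CH2O-PMB for C5; PMB = 4-methoxybenzyl) and double silylation gives the diene. Benzyl dichlorovinyl ether gives the ynone, and joining the two closes ring A, the only ring built; rings B and C come from acylphloroglucinols by geminal C-methylation.
End game: the arms are opened one after the other as o-quinone methides. The PMB arm goes first (DDQ, then base-induced carbonate transfer, trapped by ring B), the methyl ether arm second (acid, trapped by ring C), and the C6 benzyl ether is hydrogenolysed last. C3 and C5 become equivalent once C6–OH is free, so only the order of opening matters.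
Stereochemistry: the target has no stereocentre and no fixed alkene geometry, so nothing has to be set.

Key step: step 8

Remark: rings B and C are drawn in the enol tautomer of the target SMILES; the β-keto ester and the cycloadduct are racemic or diastereomeric mixtures and the silyl enol ethers are E/Z mixtures, so their SMILES carry no descriptors, and all of this information disappears when ring A aromatises.

Step 1
Reactants: 1 4-methoxybenzyl alcohol; 2 methyl acrylate
Product: 3 methyl 3-[(4-methoxybenzyl)oxy]propanoate
Conditions: KOtBu (5 mol%), THF, 0 → 23 °C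
Reagents that add atoms: none
Why: Base-catalysed oxa-Michael addition of a primary alkoxide to an acrylate is reliable, and any transesterified material converges on the same acid in step 2.

Step 2
Reactants: 3 methyl 3-[(4-methoxybenzyl)oxy]propanoate
Product: 4 3-[(4-methoxybenzyl)oxy]propanoic acid
Conditions: LiOH (1.5 equiv), THF/H2O, 23 °C; then 1 M HCl to pH 3
Reagents that add atoms: lithium hydroxide, [Li+].[OH-] (oxygen of the new OH)
Why: In this saponification at room temperature, hydroxide should attack the ester carbonyl much faster than it provokes retro-oxa-Michael loss of the alkoxide.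

Step 3
Reactants: 4 3-[(4-methoxybenzyl)oxy]propanoic acid; 5 methyl 3-methoxypropanoate
Product: 8 methyl 5-[(4-methoxybenzyl)oxy]-2-(methoxymethyl)-3-oxopentanoate (racemic), via acyl imidazolide 6 (not isolated), via lithium ester enolate 7 (not isolated)
Conditions: 4, 1,1'-carbonyldiimidazole (1.1 equiv), THF, 23 °C; transferred into 5 (3.3 equiv)/LiN(iPr)2 (3.2 equiv), THF, −78 °C; sat. aq NH4Cl at −78 °C
Reagents that add atoms: 1,1'-carbonyldiimidazole, O=C(n1ccnc1)n1ccnc1 (imidazolyl group of 6 only); LiN(iPr)2, [Li+].CC(C)[N-]C(C)C (lithium of 7 only)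
Why: In this crossed Claisen acylation of a preformed lithium ester enolate by an acyl imidazolide, 7 should be acylated at −78 °C faster than it loses methoxide, the excess of cheap 5 absorbs the acidic protons of imidazole and of 8, and C-acylation puts the methoxymethyl arm on C2 without the O-alkylation that chloromethyl ethers tend to give with β-keto ester enolates.

Step 4
Reactants: 8 methyl 5-[(4-methoxybenzyl)oxy]-2-(methoxymethyl)-3-oxopentanoate
Product: 9 methyl 5-[(4-methoxybenzyl)oxy]-2-(methoxymethyl)-3-(trimethylsilyloxy)pent-2-enoate (E/Z mixture)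
Conditions: Me3SiCl (1.8 equiv), Et3N (1.6 equiv), toluene, 23 °C, 48–72 h; filtration under Ar
Reagents that add atoms: chlorotrimethylsilane, C[Si](C)(C)Cl
Why: Silyl enol ether formation from the enol of a β-keto ester runs with an amine base that is too weak to expel either β-alkoxide.

Step 5
Reactants: 9 methyl 5-[(4-methoxybenzyl)oxy]-2-(methoxymethyl)-3-(trimethylsilyloxy)pent-2-enoate
Product: 11 1-methoxy-2-(methoxymethyl)-5-[(4-methoxybenzyl)oxy]-1,3-bis(trimethylsilyloxy)penta-1,3-diene (E/Z mixture), via lithium dienolate 10 (not isolated)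
Conditions: 9, Me3SiCl (2.0 equiv), THF, −78 °C; LiN(iPr)2 (1.5 equiv) added slowly; −78 → 0 °C; pentane, filtration under Ar, used crude
Reagents that add atoms: chlorotrimethylsilane, C[Si](C)(C)Cl; LiN(iPr)2, [Li+].CC(C)[N-]C(C)C (lithium of 10 only)
Why: γ-Deprotonation of a 3-silyloxy enoate followed by O-silylation of the ester dienolate is the standard entry to 1-alkoxy-1,3-bis(silyloxy)dienes, and keeping Me3SiCl present from the start (in situ quench) should trap 10 before vinylogous β-elimination of the PMB oxide sets in.

Step 6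
Reactants: 12 benzyl alcohol; 13 trichloroethylene
Product: 15 benzyl (E)-1,2-dichlorovinyl ether, via dichloroacetylene 14 (not isolated)
Conditions: KH (1.2 equiv), THF, 0 °C; 13 (1.1 equiv), −50 → 23 °C
Reagents that add atoms: none
Why: The potassium alkoxide dehydrochlorinates 13 to 14 and then adds to it in anti fashion (nucleophilic addition to a haloalkyne), which is the established way to (E)-1,2-dichlorovinyl ethers.

Step 7
Reactants: 15 benzyl (E)-1,2-dichlorovinyl ether; 16 N-methoxy-N-methylbutanamide
Product: 19 1-(benzyloxy)hex-1-yn-3-one, via benzyl chloroethynyl ether 17 (not isolated), via lithium benzyloxyacetylide 18 (not isolated)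
Conditions: n-BuLi (2.2 equiv), THF, −78 → −40 °C; 16 (1.0 equiv), −78 → −20 °C; cold sat. aq NH4Cl; kept below 0 °C and used promptly
Reagents that add atoms: n-butyllithium, [Li]CCCC (lithium of 18 only)
Why: β-Elimination and chlorine–lithium exchange give the lithium alkoxyacetylide, and its acylation by a Weinreb amide (Weinreb ketone synthesis) stops at the ketone because the chelated tetrahedral adduct lasts until the quench.

Step 8
Reactants: 11 1-methoxy-2-(methoxymethyl)-5-[(4-methoxybenzyl)oxy]-1,3-bis(trimethylsilyloxy)penta-1,3-diene; 19 1-(benzyloxy)hex-1-yn-3-one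
Product: 22 1-[2-(benzyloxy)-4,6-dihydroxy-5-(methoxymethyl)-3-{[(4-methoxybenzyl)oxy]methyl}phenyl]butan-1-one, via cyclohexadiene ketal 20 (not isolated), via bis(silyl ether) arene 21 (not isolated)
Conditions: 11 (1.6 equiv), 19, toluene (1 M), Ar, no Lewis acid, −40 → 30 °C; then 10% aq citric acid/THF, 0 °C
Reagents that add atoms: none
Why: Proposed new method: the closest known reaction type is the Diels–Alder reaction of 1-alkoxy-1,3-bis(silyloxy)dienes with acetylenic ketones and esters followed by aromatisation to acylresorcinols, whereas a β-alkoxy ynone as dienophile and a diene carrying two alkoxymethyl groups have not been shown. The CH terminus of the diene (future C5), to which both oxygen donors push electron density, should bond to the benzyloxy-bearing alkyne carbon β to the ketone (bond C5–C6) and the ketene acetal carbon to the α-carbon (bond C1–C2), either in an asynchronous [4+2] cycloaddition or by Mukaiyama–Michael addition followed by 6-(enolexo)-exo-trig attack of the allenolate carbon on the O-silylated ester carbon. Ring A is thereby closed as the cyclohexa-1,4-diene ketal 20, 1,4-elimination of methanol gives arene 21, and the mild aqueous acid takes off both silyl groups. The two stereocentres of 20 are uncontrolled and vanish on aromatisation, so no stereocontrol is needed. The step needs regioselectivity and 1,4- rather than 1,2-addition: the ketone polarises the ynone and the ketene acetal polarises the diene in the matching sense, while leaving out any Lewis acid keeps the carbonyl carbon unactivated and the allylic ether arms of 11 from ionising. The temperature stays at or below 30 °C because benzyl alkynyl ethers undergo [3,3]-sigmatropic rearrangement on heating.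

Step 9
Reactants: 22 1-[2-(benzyloxy)-4,6-dihydroxy-5-(methoxymethyl)-3-{[(4-methoxybenzyl)oxy]methyl}phenyl]butan-1-one
Product: 23 5-(benzyloxy)-6-butanoyl-2-(methoxymethyl)-4-{[(4-methoxybenzyl)oxy]methyl}-1,3-phenylene di-tert-butyl bis(carbonate) (ring A: C2 and C4 as OBoc)
Conditions: Boc2O (3 equiv), 4-(dimethylamino)pyridine (0.2 equiv), iPr2NEt (3 equiv), CH2Cl2, 0 → 23 °C
Reagents that add atoms: di-tert-butyl dicarbonate, CC(C)(C)OC(=O)OC(=O)OC(C)(C)C
Why: Nucleophile-catalysed O-acylation of phenols caps both hydroxyls, which lowers the electron density of ring A for step 10 and places on C4–O the group that later becomes the leaving group of the C5 arm.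

Step 10
Reactants: 23 ring A bis(carbonate) with CH2OMe and CH2O-PMB arms
Product: 24 5-(benzyloxy)-6-butanoyl-4-(hydroxymethyl)-2-(methoxymethyl)-1,3-phenylene di-tert-butyl bis(carbonate)
Conditions: DDQ (2,3-dichloro-5,6-dicyano-1,4-benzoquinone, 1.3 equiv), CH2Cl2/pH 7 phosphate buffer (10:1), 0 °C
Reagents that add atoms: none
Why: In this oxidative PMB ether cleavage, DDQ abstracts hydride from the anisyl CH2 because ring A, carrying a ketone and two carbonates, is much harder to oxidise, so the CH2OMe arm, the aryl benzyl ether and the carbonates should stay.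

Step 11
Reactants: 25 1-(2,4,6-trihydroxyphenyl)ethan-1-one
Product: 27 acetylfilicinic acid (2-acetyl-3,5-dihydroxy-4,4-dimethylcyclohexa-2,5-dien-1-one), via monomethyl ketone 26 (not isolated)
Conditions: NaOMe (3 equiv), MeI (2.1 equiv), MeOH, 0 → 40 °C; then 1 M HCl
Reagents that add atoms: iodomethane, CI
Why: In this alkylative dearomatisation of an acylphloroglucinolate, the carbon methylated first is the most nucleophilic one and takes the second methyl group, and the limited amount of MeI leaves the last ring CH free.

Step 12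
Reactants: 24 5-(benzyloxy)-6-butanoyl-4-(hydroxymethyl)-2-(methoxymethyl)-1,3-phenylene di-tert-butyl bis(carbonate); 27 acetylfilicinic acid
Product: 29 ring A–ring B compound (ring A: C1 butyryl; C2 OBoc; C3 CH2OMe; C4 OH; C5 CH2 bonded to C6 of 2-acetyl-3,5-dihydroxy-4,4-dimethylcyclohexa-2,5-dien-1-one; C6 OBn), via o-quinone methide 28 (not isolated)
Conditions: 24, 27 (1.2 equiv), THF, −78 °C; tBuMgCl (3.4 equiv); −78 → 23 °C; sat. aq NH4Cl
Reagents that add atoms: none
Why: This is anionic o-quinone methide generation from an o-(tert-butoxycarbonyloxy)benzyl alcohol followed by Michael addition: the magnesium alkoxide takes over the C4 carbonate through a six-membered transition state, the phenoxide expels tert-butyl carbonate to give 28, and the magnesium enolate of 27 adds through its free ring carbon, while the CH2OMe arm carries too poor a leaving group to answer to base.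

Step 13
Reactants: 30 1-(2,4,6-trihydroxyphenyl)propan-1-one
Product: 32 propionylfilicinic acid (3,5-dihydroxy-4,4-dimethyl-2-propanoylcyclohexa-2,5-dien-1-one), via monomethyl ketone 31 (not isolated)
Conditions: NaOMe (3 equiv), MeI (2.1 equiv), MeOH, 0 → 40 °C; then 1 M HCl
Reagents that add atoms: iodomethane, CI
Why: This is the same alkylative dearomatisation as in step 11, with geminal C-methylation favoured at the carbon that is attacked first.

Step 14
Reactants: 29 ring A–ring B compound; 32 propionylfilicinic acid
Product: 35 C6-O-benzyl ether of the target (ring A: C2 OH; C3 CH2–ring C; C4 OH; C5 CH2–ring B; C6 OBn), via free phenol 33 (not isolated), via o-quinone methide 34 (not isolated)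
Conditions: 32 (1.5 equiv), CF3CO2H/CH2Cl2 (1:4), 0 °C; cold evaporation with toluene
Reagents that add atoms: none
Why: In this Brønsted acid-promoted benzylation of a cyclic 1,3-dicarbonyl compound by an o-hydroxybenzyl ether, CF3CO2H removes the last carbonate and ionises the methoxymethyl arm to 34 (as its protonated form), the enol carbon of 32 captures it, and C–O ionisation at 0 °C should be far faster than C–C ionisation of the bridge already present, so bridge exchange should stay minor.

Step 15
Reactants: 35 C6-O-benzyl ether of the target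
Product: 36 CNP0315613.0
Conditions: H2 (1 atm), Pd/C (10 wt% Pd), EtOAc, 23 °C
Reagents that add atoms: none
Why: Hydrogenolysis of the aryl benzyl ether is neutral and so avoids the acid- or base-induced exchange of the methylene bridges, and the chelated aryl ketone and the enolised triketones should not be reduced at atmospheric pressure.

Compound list
1 | 4-methoxybenzyl alcohol | COc1ccc(CO)cc1 | starting material
2 | methyl acrylate | C=CC(=O)OC | starting material
3 | methyl 3-[(4-methoxybenzyl)oxy]propanoate | COC(=O)CCOCc1ccc(OC)cc1 | intermediate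
4 | 3-[(4-methoxybenzyl)oxy]propanoic acid | OC(=O)CCOCc1ccc(OC)cc1 | intermediate
5 | methyl 3-methoxypropanoate | COCCC(=O)OC | starting material
6 | 1-(1H-imidazol-1-yl)-3-[(4-methoxybenzyl)oxy]propan-1-one | O=C(CCOCc1ccc(OC)cc1)n1ccnc1 | intermediate
7 | lithium enolate of methyl 3-methoxypropanoate | COCC=C([O-])OC.[Li+] | intermediate
8 | methyl 5-[(4-methoxybenzyl)oxy]-2-(methoxymethyl)-3-oxopentanoate (racemic) | COC(=O)C(COC)C(=O)CCOCc1ccc(OC)cc1 | intermediate
9 | methyl 5-[(4-methoxybenzyl)oxy]-2-(methoxymethyl)-3-(trimethylsilyloxy)pent-2-enoate (E/Z mixture) | COC(=O)C(COC)=C(CCOCc1ccc(OC)cc1)O[Si](C)(C)C | intermediate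
10 | lithium dienolate of 9 | COC([O-])=C(COC)C(O[Si](C)(C)C)=CCOCc1ccc(OC)cc1.[Li+] | intermediate
11 | 1-methoxy-2-(methoxymethyl)-5-[(4-methoxybenzyl)oxy]-1,3-bis(trimethylsilyloxy)penta-1,3-diene (E/Z mixture) | COC(O[Si](C)(C)C)=C(COC)C(O[Si](C)(C)C)=CCOCc1ccc(OC)cc1 | intermediate
12 | benzyl alcohol | OCc1ccccc1 | starting material
13 | trichloroethylene | ClC=C(Cl)Cl | starting material
14 | dichloroacetylene | ClC#CCl | intermediate
15 | benzyl (E)-1,2-dichlorovinyl ether | Cl/C=C(/Cl)OCc1ccccc1 | intermediate
16 | N-methoxy-N-methylbutanamide | CCCC(=O)N(C)OC | starting material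
17 | benzyl chloroethynyl ether | ClC#COCc1ccccc1 | intermediate
18 | lithium benzyloxyacetylide | [Li]C#COCc1ccccc1 | intermediate
19 | 1-(benzyloxy)hex-1-yn-3-one | CCCC(=O)C#COCc1ccccc1 | intermediate
20 | 1-[2-(benzyloxy)-6-methoxy-5-(methoxymethyl)-3-{[(4-methoxybenzyl)oxy]methyl}-4,6-bis(trimethylsilyloxy)cyclohexa-1,4-dien-1-yl]butan-1-one (diastereomer mixture) | CCCC(=O)C1=C(OCc2ccccc2)C(COCc2ccc(OC)cc2)C(O[Si](C)(C)C)=C(COC)C1(OC)O[Si](C)(C)C | intermediate
21 | 1-[2-(benzyloxy)-5-(methoxymethyl)-3-{[(4-methoxybenzyl)oxy]methyl}-4,6-bis(trimethylsilyloxy)phenyl]butan-1-one | CCCC(=O)c1c(O[Si](C)(C)C)c(COC)c(O[Si](C)(C)C)c(COCc2ccc(OC)cc2)c1OCc1ccccc1 | intermediate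
22 | 1-[2-(benzyloxy)-4,6-dihydroxy-5-(methoxymethyl)-3-{[(4-methoxybenzyl)oxy]methyl}phenyl]butan-1-one | CCCC(=O)c1c(O)c(COC)c(O)c(COCc2ccc(OC)cc2)c1OCc1ccccc1 | intermediate
23 | 5-(benzyloxy)-6-butanoyl-2-(methoxymethyl)-4-{[(4-methoxybenzyl)oxy]methyl}-1,3-phenylene di-tert-butyl bis(carbonate) | CCCC(=O)c1c(OC(=O)OC(C)(C)C)c(COC)c(OC(=O)OC(C)(C)C)c(COCc2ccc(OC)cc2)c1OCc1ccccc1 | intermediate
24 | 5-(benzyloxy)-6-butanoyl-4-(hydroxymethyl)-2-(methoxymethyl)-1,3-phenylene di-tert-butyl bis(carbonate) | CCCC(=O)c1c(OC(=O)OC(C)(C)C)c(COC)c(OC(=O)OC(C)(C)C)c(CO)c1OCc1ccccc1 | intermediate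
25 | 1-(2,4,6-trihydroxyphenyl)ethan-1-one | CC(=O)c1c(O)cc(O)cc1O | starting material
26 | 1-(2,4,6-trihydroxy-3-methylphenyl)ethan-1-one | CC(=O)c1c(O)cc(O)c(C)c1O | intermediate
27 | acetylfilicinic acid (2-acetyl-3,5-dihydroxy-4,4-dimethylcyclohexa-2,5-dien-1-one) | CC(=O)C1=C(O)C(C)(C)C(O)=CC1=O | intermediate
28 | o-quinone methide of ring A (C4=O, C5=CH2; C2 OBoc; C3 CH2OMe; C6 OBn) | C=C1C(=O)C(COC)=C(OC(=O)OC(C)(C)C)C(C(=O)CCC)=C1OCc1ccccc1 | intermediate
29 | ring A–ring B compound (C2 OBoc; C3 CH2OMe; C4 OH; C5 CH2–acetylfilicinic acid; C6 OBn) | CCCC(=O)c1c(OC(=O)OC(C)(C)C)c(COC)c(O)c(CC2=C(O)C(C)(C)C(O)=C(C(C)=O)C2=O)c1OCc1ccccc1 | intermediate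
30 | 1-(2,4,6-trihydroxyphenyl)propan-1-one | CCC(=O)c1c(O)cc(O)cc1O | starting material
31 | 1-(2,4,6-trihydroxy-3-methylphenyl)propan-1-one | CCC(=O)c1c(O)cc(O)c(C)c1O | intermediate
32 | propionylfilicinic acid (3,5-dihydroxy-4,4-dimethyl-2-propanoylcyclohexa-2,5-dien-1-one) | CCC(=O)C1=C(O)C(C)(C)C(O)=CC1=O | intermediate
33 | 29 without the carbonate (C2 OH) | CCCC(=O)c1c(O)c(COC)c(O)c(CC2=C(O)C(C)(C)C(O)=C(C(C)=O)C2=O)c1OCc1ccccc1 | intermediate
34 | o-quinone methide of the ring A–ring B compound (C2=O, C3=CH2) | C=C1C(=O)C(C(=O)CCC)=C(OCc2ccccc2)C(CC2=C(O)C(C)(C)C(O)=C(C(C)=O)C2=O)=C1O | intermediate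
35 | C6-O-benzyl ether of the target | CCCC(=O)c1c(O)c(CC2=C(O)C(C)(C)C(O)=C(C(=O)CC)C2=O)c(O)c(CC2=C(O)C(C)(C)C(O)=C(C(C)=O)C2=O)c1OCc1ccccc1 | intermediate
36 | CNP0315613.0 | CCCC(=O)c1c(O)c(CC2=C(O)C(C)(C)C(O)=C(C(C)=O)C2=O)c(O)c(CC2=C(O)C(C)(C)C(O)=C(C(=O)CC)C2=O)c1O | target

Total step count: 15.
Longest linear sequence: 11 steps (1, 2, 3, 4, 5, 8, 9, 10, 12, 14, 15).

Steps most likely to fail

Step 8.
- What may go wrong:
  - Bond formation may be slow, because the donor oxygen lowers the electrophilicity of the alkyne and the crowded diene populates its s-cis form poorly.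
  - The benzyl ynol ether may rearrange sigmatropically before it is consumed.
  - The reaction may stall after the first C–C bond.
  - The diene may lose an arm alkoxide.
- Fallback: this uses known chemistry in which ring A is bought instead of built. It sets out from 27 and comes back at 36. A Mannich reaction of 27 with aqueous formaldehyde and piperidine in ethanol gives 2-acetyl-3,5-dihydroxy-4,4-dimethyl-6-(piperidin-1-ylmethyl)cyclohexa-2,5-dien-1-one F2. Heating F2 in ethanol with an excess of commercial 1-(2,4,6-trihydroxyphenyl)butan-1-one F1 releases piperidine and the methylene triketone. This alkylates one free ring position and gives the two-ring compound 2-acetyl-6-(3-butanoyl-2,4,6-trihydroxybenzyl)-3,5-dihydroxy-4,4-dimethylcyclohexa-2,5-dien-1-one F3; the excess of F1 secures monoalkylation. The analogous Mannich base made from 32, 3,5-dihydroxy-4,4-dimethyl-6-(piperidin-1-ylmethyl)-2-propanoylcyclohexa-2,5-dien-1-one F4, then alkylates the last free position of F3 to give 36.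

Step 12.
- What may go wrong:
  - The carbonate may transfer to an enolate oxygen of 27 instead of to the benzylic alkoxide.
  - The o-quinone methide may condense with itself.
  - tert-Butoxide may capture the o-quinone methide.
  - The enolate may attack through O instead of C.
- Fallback: this changes the oxidation level of the arm. It sets out from 24 and comes back at 35. Dess–Martin periodinane oxidises 24 to 5-(benzyloxy)-6-butanoyl-4-formyl-2-(methoxymethyl)-1,3-phenylene di-tert-butyl bis(carbonate) F5. A three-component reductive alkylation of 27 follows (Knoevenagel condensation, then transfer hydrogenation by Hantzsch ester, L-proline catalysis, CH2Cl2, 23 °C). It gives the doubly carbonate-protected ring A–ring B compound F6. F6 takes the place of 29 under the conditions of step 14, where CF3CO2H strips both carbonates and 32 is attached.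

Step 3.
- What may go wrong:
  - The lithium enolate may lose methoxide by β-elimination before it is acylated.
  - Proton transfer from the acyl donor may quench the enolate.
- Fallback: this uses a doubly stabilised nucleophile instead of a simple ester enolate. It sets out from 4 (through 6) and comes back at 8. Commercial dimethyl 2-(methoxymethylidene)malonate F7 is hydrogenated (H2, Pd/C, MeOH) to dimethyl 2-(methoxymethyl)malonate F8. One equivalent of KOH in MeOH gives potassium methyl 2-(methoxymethyl)malonate F9. Its magnesium enolate (MgCl2, Et3N, MeCN) is acylated by 6 and loses CO2 (decarboxylative Claisen condensation of a malonic half-ester) to give 8.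

Further compounds
F1 | step 8 | 1-(2,4,6-trihydroxyphenyl)butan-1-one | CCCC(=O)c1c(O)cc(O)cc1O
F2 | step 8 | 2-acetyl-3,5-dihydroxy-4,4-dimethyl-6-(piperidin-1-ylmethyl)cyclohexa-2,5-dien-1-one | CC(=O)C1=C(O)C(C)(C)C(O)=C(CN2CCCCC2)C1=O
F3 | step 8 | 2-acetyl-6-(3-butanoyl-2,4,6-trihydroxybenzyl)-3,5-dihydroxy-4,4-dimethylcyclohexa-2,5-dien-1-one | CCCC(=O)c1c(O)cc(O)c(CC2=C(O)C(C)(C)C(O)=C(C(C)=O)C2=O)c1O
F4 | step 8 | 3,5-dihydroxy-4,4-dimethyl-6-(piperidin-1-ylmethyl)-2-propanoylcyclohexa-2,5-dien-1-one | CCC(=O)C1=C(O)C(C)(C)C(O)=C(CN2CCCCC2)C1=O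
F5 | step 12 | 5-(benzyloxy)-6-butanoyl-4-formyl-2-(methoxymethyl)-1,3-phenylene di-tert-butyl bis(carbonate) | CCCC(=O)c1c(OC(=O)OC(C)(C)C)c(COC)c(OC(=O)OC(C)(C)C)c(C=O)c1OCc1ccccc1
F6 | step 12 | doubly carbonate-protected ring A–ring B compound (C2 and C4 OBoc; C3 CH2OMe; C5 CH2–acetylfilicinic acid; C6 OBn) | CCCC(=O)c1c(OC(=O)OC(C)(C)C)c(COC)c(OC(=O)OC(C)(C)C)c(CC2=C(O)C(C)(C)C(O)=C(C(C)=O)C2=O)c1OCc1ccccc1
F7 | step 3 | dimethyl 2-(methoxymethylidene)malonate | COC=C(C(=O)OC)C(=O)OC
F8 | step 3 | dimethyl 2-(methoxymethyl)malonate | COCC(C(=O)OC)C(=O)OC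
F9 | step 3 | potassium methyl 2-(methoxymethyl)malonate | COCC(C(=O)OC)C(=O)[O-].[K+]
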